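Ring B is not attached to ring A by arene coupling; it is grown on the ring A oxygen. Ring B is cut at C2'–C3', C3'–C4', C5'–C6' and C1'–C6', which leads back to methoxyacetylene and an α-diazo enone whose β-carbon already carries ring A as an aryl enol ether and whose α-carbon carries the ester that becomes the C2' CH2OH. One operation (Wolff shift, ketene [2+2], 4π opening, 6π closure) builds ring B and exploits its pattern: oxygens at C1', C4' and C6' around a single carbon substituent at C2', with C6'–OH emerging as the only free phenol, ready for prenylation.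

Key step: step 5

Labels: in ring B, C1' bears the ether oxygen to ring A, C2' the CH2OH, C4' the OMe and C6' the O-prenyl. ArO stands for the ring A group 2-(methoxycarbonyl)-5-methyl-3-[(3-methylbut-2-en-1-yl)oxy]phenoxy.

Remark on the chemistry: the aryl enol ethers on the way to the diazo enone are drawn as E isomers. A Z isomer, should it form, can be carried along, because this carbon ends as aromatic C1' and its geometry is lost.

Step 1
Reactants: 1 methyl 2,6-dihydroxy-4-methylbenzoate; 2 prenyl bromide (1-bromo-3-methylbut-2-ene)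
Product: 3 methyl 2-hydroxy-4-methyl-6-[(3-methylbut-2-en-1-yl)oxy]benzoate
Conditions: K2CO3 (1.2 equiv), 2 (1.0 equiv), acetone, 56 °C
Reagents that add atoms: none
Why: Williamson O-alkylation, in which the hydroxyl left after the first alkylation is locked in a hydrogen bond to the ester carbonyl and is much less nucleophilic, so that one equivalent of 2 should stop the reaction at the mono-ether.

Step 2
Reactants: 3 methyl 2-hydroxy-4-methyl-6-[(3-methylbut-2-en-1-yl)oxy]benzoate; 4 ethyl 2-(ethoxymethylidene)-3-oxobutanoate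
Product: 5 ethyl (2E)-2-(ArO-methylidene)-3-oxobutanoate
Conditions: 4 (3 equiv), Cs2CO3 (0.2 equiv), toluene, 110 °C, EtOH distilled off
Reagents that add atoms: none
Why: Nucleophilic vinylic substitution (addition–elimination) of the phenoxide of 3 at the ethoxymethylene carbon of the doubly activated acceptor 4 is a known exchange for alkoxymethylene 1,3-dicarbonyl compounds; it is an equilibrium, pulled toward 5 by the excess of 4 and by continuous removal of ethanol, while the hindered ring A ester and the prenyl ether are not touched.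

Step 3
Reactants: 5 ethyl (2E)-2-(ArO-methylidene)-3-oxobutanoate
Product: 7 ethyl (2E)-4-diazo-2-(ArO-methylidene)-3-oxobutanoate, via trifluoroacetyl diketone 6 (not isolated)
Conditions: LiN(SiMe3)2 (1.1 equiv), THF, −78 °C; CF3CO2CH2CF3, −78 °C; aq. HCl work-up; crude 6, MsN3, Et3N, H2O (1 equiv), MeCN, 20 °C
Reagents that add atoms: methanesulfonyl azide, CS(=O)(=O)N=[N+]=[N-] (both diazo nitrogens); 2,2,2-trifluoroethyl trifluoroacetate, O=C(OCC(F)(F)F)C(F)(F)F (the CF3CO group of 6 only, lost again on diazo transfer)
Why: Detrifluoroacetylative diazo transfer, in which the hindered amide base enolizes the methyl ketone kinetically at −78 °C, Claisen trifluoroacetylation gives the activated 1,3-diketone 6 and MsN3 transfers N2 with loss of the trifluoroacetyl group, is the established route to α'-diazo α,β-enones, and the esters and the prenyl alkene should be inert to it.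

Step 4
Reactants: 8 chloroacetaldehyde dimethyl acetal (2-chloro-1,1-dimethoxyethane)
Product: 11 methoxyacetylene, via 2-chlorovinyl methyl ether 9 (not isolated), via sodium methoxyethynide 10 (not isolated)
Conditions: NaNH2 (3.2 equiv), liquid NH3, −33 °C; NH3 evaporated; aq. NaCl, −70 to 20 °C; distilled into ClCH2CH2Cl at −20 °C and used at once
Reagents that add atoms: none
Why: Two successive base-induced eliminations (methanol, then HCl) followed by deprotonation give the sodium acetylide, which is protonated on aqueous quench; this is the standard preparation of alkoxyacetylenes from chloroacetaldehyde acetals.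

Step 5
Reactants: 7 ethyl (2E)-4-diazo-2-(ArO-methylidene)-3-oxobutanoate; 11 methoxyacetylene
Product: 16 methyl 2-[2-(ethoxycarbonyl)-6-hydroxy-4-methoxyphenoxy]-4-methyl-6-[(3-methylbut-2-en-1-yl)oxy]benzoate, via vinylketene 12 (not isolated), via vinylcyclobutenone 13 (not isolated), via dienylketene 14 (not isolated), via cyclohexadienone 15 (not isolated)
Conditions: 11 (5 equiv), ClCH2CH2Cl (0.05 M), hν (365 nm), 20 °C, sealed Pyrex tube; then 80 °C
Reagents that add atoms: none
Why: Excitation of the diazo ketone expels N2 and the alkenyl carbon C2' shifts from C6' to C3' (photochemical Wolff rearrangement), giving vinylketene 12 with the aryloxy group on its terminal carbon and the ester on its internal carbon. The ynol ether 11, nucleophilic at its unsubstituted carbon, adds to the ketene in a regioselective [2+2] (bonds C5'–C6' and C3'–C4') to give the 3-methoxy-4-vinylcyclobutenone 13, which at 80 °C opens by 4π electrocyclic cleavage of C3'–C6' to dienylketene 14. Ring B is then closed by a thermal 6π electrocyclization (disrotatory, C6' onto the aryloxy-bearing C1') to dienone 15, and enolization gives phenol 16; the stereocenters of 13 and 15 are transient and vanish on aromatization, so none has to be controlled. The closest known reaction type is the Danheiser benzannulation of vinylketenes, generated by photo-Wolff rearrangement of unsaturated α-diazo ketones, with alkoxyacetylenes to give resorcinol monoethers. The required regiochemistry (OMe at C4', meta to the new C6'–OH) follows from the polarization of the ynol ether, and chemoselectivity rests on the excess of this very reactive ketenophile over the unactivated prenyl alkene, on dilution to limit acylation of 16 by the ketene, and on 365 nm light, which the aryl prenyl ether does not absorb.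

Step 6
Reactants: 16 methyl 2-[2-(ethoxycarbonyl)-6-hydroxy-4-methoxyphenoxy]-4-methyl-6-[(3-methylbut-2-en-1-yl)oxy]benzoate; 2 prenyl bromide
Product: 17 methyl 2-{2-(ethoxycarbonyl)-4-methoxy-6-[(3-methylbut-2-en-1-yl)oxy]phenoxy}-4-methyl-6-[(3-methylbut-2-en-1-yl)oxy]benzoate
Conditions: K2CO3 (1.5 equiv), 2 (1.2 equiv), DMF, 40 °C
Reagents that add atoms: none
Why: Williamson O-alkylation of the only free hydroxyl (C6'–OH), under conditions to which both esters, the diaryl ether and the first prenyl ether are inert.

Step 7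
Reactants: 17 methyl 2-{2-(ethoxycarbonyl)-4-methoxy-6-[(3-methylbut-2-en-1-yl)oxy]phenoxy}-4-methyl-6-[(3-methylbut-2-en-1-yl)oxy]benzoate
Product: 19 methyl 2-{2-(hydroxymethyl)-4-methoxy-6-[(3-methylbut-2-en-1-yl)oxy]phenoxy}-4-methyl-6-[(3-methylbut-2-en-1-yl)oxy]benzoate (target), via aldehyde 18 (not isolated)
Conditions: i-Bu2AlH (2.2 equiv), CH2Cl2, −78 to −40 °C; aq. KNaC4H4O6 work-up
Reagents that add atoms: none
Why: Chemoselective hydride reduction of an ester, in which the ring B ethyl ester, having a single ortho substituent, is reduced through aldehyde 18 to the benzylic alcohol, whereas the ring A methyl ester is shielded by two ortho oxygen substituents (O-prenyl and aryloxy) and should survive a limited amount of i-Bu2AlH at low temperature; the aryl allyl ethers and alkenes are inert.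

Compound list
1 | methyl 2,6-dihydroxy-4-methylbenzoate | COC(=O)c1c(O)cc(C)cc1O | starting material
2 | prenyl bromide (1-bromo-3-methylbut-2-ene) | CC(C)=CCBr | starting material
3 | methyl 2-hydroxy-4-methyl-6-[(3-methylbut-2-en-1-yl)oxy]benzoate | COC(=O)c1c(O)cc(C)cc1OCC=C(C)C | intermediate
4 | ethyl 2-(ethoxymethylidene)-3-oxobutanoate (E/Z mixture as supplied) | CCOC=C(C(C)=O)C(=O)OCC | starting material
5 | ethyl (2E)-2-({2-(methoxycarbonyl)-5-methyl-3-[(3-methylbut-2-en-1-yl)oxy]phenoxy}methylidene)-3-oxobutanoate | COC(=O)c1c(OCC=C(C)C)cc(C)cc1O/C=C(/C(=O)OCC)C(C)=O | intermediate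
6 | ethyl (2E)-6,6,6-trifluoro-2-({2-(methoxycarbonyl)-5-methyl-3-[(3-methylbut-2-en-1-yl)oxy]phenoxy}methylidene)-3,5-dioxohexanoate | COC(=O)c1c(OCC=C(C)C)cc(C)cc1O/C=C(/C(=O)OCC)C(=O)CC(=O)C(F)(F)F | intermediate (not isolated)
7 | ethyl (2E)-4-diazo-2-({2-(methoxycarbonyl)-5-methyl-3-[(3-methylbut-2-en-1-yl)oxy]phenoxy}methylidene)-3-oxobutanoate | COC(=O)c1c(OCC=C(C)C)cc(C)cc1O/C=C(/C(=O)OCC)C(=O)C=[N+]=[N-] | intermediate (key-step precursor)
8 | chloroacetaldehyde dimethyl acetal (2-chloro-1,1-dimethoxyethane) | COC(CCl)OC | starting material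
9 | 2-chlorovinyl methyl ether (1-chloro-2-methoxyethene, E/Z mixture, geometry of no consequence) | COC=CCl | intermediate (not isolated)
10 | sodium methoxyethynide | [Na+].[C-]#COC | intermediate (not isolated)
11 | methoxyacetylene (methoxyethyne) | COC#C | intermediate
12 | vinylketene, ethyl (2E)-2-({2-(methoxycarbonyl)-5-methyl-3-[(3-methylbut-2-en-1-yl)oxy]phenoxy}methylidene)-4-oxobut-3-enoate | COC(=O)c1c(OCC=C(C)C)cc(C)cc1O/C=C(/C(=O)OCC)C=C=O | intermediate (not isolated)
13 | vinylcyclobutenone, ethyl (2E)-3-{2-(methoxycarbonyl)-5-methyl-3-[(3-methylbut-2-en-1-yl)oxy]phenoxy}-2-(2-methoxy-4-oxocyclobut-2-en-1-yl)prop-2-enoate, racemic at the ring carbon | COC(=O)c1c(OCC=C(C)C)cc(C)cc1O/C=C(/C(=O)OCC)C1C(=O)C=C1OC | intermediate (not isolated)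
14 | dienylketene, ethyl (2E,3E)-4-methoxy-2-({2-(methoxycarbonyl)-5-methyl-3-[(3-methylbut-2-en-1-yl)oxy]phenoxy}methylidene)-6-oxohexa-3,5-dienoate | COC(=O)c1c(OCC=C(C)C)cc(C)cc1O/C=C(/C(=O)OCC)\C=C(OC)/C=C=O | intermediate (not isolated)
15 | cyclohexadienone, ethyl 3-methoxy-6-{2-(methoxycarbonyl)-5-methyl-3-[(3-methylbut-2-en-1-yl)oxy]phenoxy}-5-oxocyclohexa-1,3-diene-1-carboxylate, racemic | COC(=O)c1c(OCC=C(C)C)cc(C)cc1OC1C(=O)C=C(OC)C=C1C(=O)OCC | intermediate (not isolated)
16 | methyl 2-[2-(ethoxycarbonyl)-6-hydroxy-4-methoxyphenoxy]-4-methyl-6-[(3-methylbut-2-en-1-yl)oxy]benzoate | COC(=O)c1c(OCC=C(C)C)cc(C)cc1Oc1c(C(=O)OCC)cc(OC)cc1O | intermediate (key-step product)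
17 | methyl 2-{2-(ethoxycarbonyl)-4-methoxy-6-[(3-methylbut-2-en-1-yl)oxy]phenoxy}-4-methyl-6-[(3-methylbut-2-en-1-yl)oxy]benzoate | COC(=O)c1c(OCC=C(C)C)cc(C)cc1Oc1c(C(=O)OCC)cc(OC)cc1OCC=C(C)C | intermediate
18 | methyl 2-{2-formyl-4-methoxy-6-[(3-methylbut-2-en-1-yl)oxy]phenoxy}-4-methyl-6-[(3-methylbut-2-en-1-yl)oxy]benzoate | COC(=O)c1c(OCC=C(C)C)cc(C)cc1Oc1c(C=O)cc(OC)cc1OCC=C(C)C | intermediate (not isolated)
19 | methyl 2-{2-(hydroxymethyl)-4-methoxy-6-[(3-methylbut-2-en-1-yl)oxy]phenoxy}-4-methyl-6-[(3-methylbut-2-en-1-yl)oxy]benzoate | COC(=O)c1c(OCC=C(C)C)cc(C)cc1Oc1c(CO)cc(OC)cc1OCC=C(C)C | target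

Total step count: 7. Longest linear sequence: 6 steps (1, 2, 3, 5, 6, 7); step 4 is a one-step side branch.

Steps most likely to fail

1. Step 5. The vinylketene may be consumed by acylating the phenol as it forms or by dimerizing before the [2+2]. The excited diazo ketone may also be diverted, for instance by attack of the neighbouring ester carbonyl on the carbene, and the cyclobutenone may not open cleanly on heating. Fallback: ring B is brought in preformed and the ether bond is made by Ullmann coupling, setting out from phenol 3 and coming back to the route at 19. Commercial methyl 3-hydroxy-5-methoxybenzoate (COC(=O)c1cc(O)cc(OC)c1) would be acetylated (Ac2O, pyridine) to methyl 3-acetoxy-5-methoxybenzoate F1. Bromination para to the methoxy group (NBS, cat. CF3CO2H, MeCN) should give methyl 3-acetoxy-2-bromo-5-methoxybenzoate F2. Deacetylation (K2CO3, MeOH) would give methyl 2-bromo-3-hydroxy-5-methoxybenzoate F3, and prenylation with 2 (K2CO3, DMF) methyl 2-bromo-5-methoxy-3-[(3-methylbut-2-en-1-yl)oxy]benzoate F4. Phenol 3 and F4 would then be coupled (CuI, N,N-dimethylglycine, Cs2CO3, dioxane, 100 °C), the ortho ester assisting the copper-mediated substitution, to methyl 2-{4-methoxy-2-(methoxycarbonyl)-6-[(3-methylbut-2-en-1-yl)oxy]phenoxy}-4-methyl-6-[(3-methylbut-2-en-1-yl)oxy]benzoate F5. The i-Bu2AlH reduction of step 7, applied to F5, should reduce the less hindered ring B ester and give 19.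

2. Step 2. The exchange of ethoxide for the hindered, hydrogen-bonded aryloxide is an equilibrium that favours the ethoxy compound. Displacement may stay incomplete even with removal of ethanol, and liberated ethoxide may degrade 4 by retro-Claisen cleavage at 110 °C. Fallback: the reversible exchange is replaced by an irreversible vinylic substitution of chloride, setting out from 4 (with phenol 3) and coming back at 5. Hydrolysis of 4 (NaOH, 1 equiv, aq. EtOH, 0 °C) would give the sodium enolate of ethyl 2-formyl-3-oxobutanoate F6. Treatment with oxalyl chloride and catalytic DMF (CH2Cl2, 0 °C) should convert it into ethyl 2-(chloromethylidene)-3-oxobutanoate F7. The phenoxide of 3 (K2CO3, MeCN, 0 to 20 °C) would then displace chloride by addition–elimination to give 5.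

3. Step 3. The amide base, or water and Et3N during the diazo transfer, may add to the aryloxy-bearing carbon and expel phenol 3 by addition–elimination, or the enolate may condense with a second molecule of the acceptor. Fallback: the order of events is inverted so that the diazo group is in place before the good aryloxide leaving group exists, setting out from 4 (with phenol 3) and coming back at 7. The same detrifluoroacetylative diazo transfer on 4 (LiN(SiMe3)2, CF3CO2CH2CF3; MsN3, Et3N, H2O, MeCN) would pass through ethyl 2-(ethoxymethylidene)-6,6,6-trifluoro-3,5-dioxohexanoate F8, not isolated, to ethyl 4-diazo-2-(ethoxymethylidene)-3-oxobutanoate F9. Exchange of its ethoxy group with phenol 3 (Cs2CO3 cat., toluene, 50 to 60 °C, ethanol stripped under reduced pressure) should then give 7.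

Further compounds
F1 | step 5 | methyl 3-acetoxy-5-methoxybenzoate | COC(=O)c1cc(OC(C)=O)cc(OC)c1
F2 | step 5 | methyl 3-acetoxy-2-bromo-5-methoxybenzoate | COC(=O)c1c(Br)c(OC(C)=O)cc(OC)c1
F3 | step 5 | methyl 2-bromo-3-hydroxy-5-methoxybenzoate | COC(=O)c1c(Br)c(O)cc(OC)c1
F4 | step 5 | methyl 2-bromo-5-methoxy-3-[(3-methylbut-2-en-1-yl)oxy]benzoate | COC(=O)c1c(Br)c(OCC=C(C)C)cc(OC)c1
F5 | step 5 | methyl 2-{4-methoxy-2-(methoxycarbonyl)-6-[(3-methylbut-2-en-1-yl)oxy]phenoxy}-4-methyl-6-[(3-methylbut-2-en-1-yl)oxy]benzoate | COC(=O)c1c(OCC=C(C)C)cc(C)cc1Oc1c(C(=O)OC)cc(OC)cc1OCC=C(C)C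
F6 | step 2 | sodium enolate of ethyl 2-formyl-3-oxobutanoate | [Na+].CCOC(=O)C(=C[O-])C(C)=O
F7 | step 2 | ethyl 2-(chloromethylidene)-3-oxobutanoate (E/Z mixture) | CCOC(=O)C(=CCl)C(C)=O
F8 | step 3 | ethyl 2-(ethoxymethylidene)-6,6,6-trifluoro-3,5-dioxohexanoate (E/Z mixture) | CCOC=C(C(=O)OCC)C(=O)CC(=O)C(F)(F)F
F9 | step 3 | ethyl 4-diazo-2-(ethoxymethylidene)-3-oxobutanoate (E/Z mixture) | CCOC=C(C(=O)OCC)C(=O)C=[N+]=[N-]
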